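**Retrosynthetic overview**
1. The (Z)-p-coumarate is made last on the C18 alcohol (phosphonoacetate acylation, Still–Gennari olefination); the diene comes from alkyl boronate 16 and chloroprene (Suzuki).
2. The C9–C11 bond is formed photochemically: the C9 radical of trans-diaxial bromohydrin 14 adds to vinyl-Bpin from the β face (sets C9); the bromohydrin sets C8.
3. The Δ8 alkene 13 comes from enone 8 by tosylhydrazone reductive transposition and desulfonylation.
4. Ring A, the only ring made, is closed by a visible-light titanocene epoxide-opening 6-endo radical cyclisation of 7 (sets C4); ring B is the bought carvone ring.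
5. Epoxide 7 comes from (S)-carvone by α′-methylation, α′-sulfonylallylation (sets C10 from C5) and epoxidation.

Assumption: the SMILES is read literally. In labdane numbering (C17 on C8, C18 = CH2O and C19 = CH3 on C4, C20 on C10) it is 4S,5S,8R,9R,10R. In the usual drawing (ring A left, β up) this means 5β-H, 10α-CH3, 4β-CH2O (equatorial), 9β side chain (axial, anti to C20) and 8α-OH (axial). These locants are used for the bicyclic compounds; carvone numbering is used for 1–7.

Step 1
Reactants: 1 (S)-(+)-carvone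
Product: 3 6-methylcarvone (C6 epimers), via lithium dienolate 2 (not isolated)
Conditions: lithium diisopropylamide (LDA), THF, −78 °C; then MeI, −78 → 0 °C
Reagents that add atoms: iodomethane, CI
Why: Kinetic α′-deprotonation of the cross-conjugated enone and C-methylation (enolate alkylation); the new C6 centre needs no control because it is planarised again in step 2.

Step 2
Reactants: 3 6-methylcarvone; 4 2,3-bis(phenylsulfonyl)prop-1-ene
Product: 6 (5R,6R)-2,6-dimethyl-6-[2-(phenylsulfonyl)prop-2-en-1-yl]-5-(prop-1-en-2-yl)cyclohex-2-en-1-one, via lithium enolate 5 (not isolated)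
Conditions: LDA, THF, −78 °C; then 4, −78 → −20 °C
Reagents that add atoms: 2,3-bis(phenylsulfonyl)prop-1-ene (4), C=C(CS(=O)(=O)c1ccccc1)S(=O)(=O)c1ccccc1
Why: The enolate adds to the CH2 terminus of the vinyl sulfone and expels benzenesulfinate (addition–elimination allylation, SN2′ type), the electrophile entering anti to the neighbouring isopropenyl group, so the quaternary carbon (future C10) carries CH3 cis and the sulfonylallyl arm trans to the C5 substituent.

Step 3
Reactants: 6 dialkylated carvone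
Product: 7 (5S,6R)-2,6-dimethyl-5-(2-methyloxiran-2-yl)-6-[2-(phenylsulfonyl)prop-2-en-1-yl]cyclohex-2-en-1-one (about 1:1 at the oxirane carbon)
Conditions: mCPBA, NaHCO3, CH2Cl2, 0 °C
Reagents that add atoms: meta-chloroperoxybenzoic acid, OOC(=O)c1cccc(Cl)c1
Why: Prilezhaev epoxidation picks the only electron-rich alkene (isopropenyl) over the enone and the vinyl sulfone; the uncontrolled epoxide centre is erased in step 4.

Step 4
Reactants: 7 epoxide
Product: 8 (4aR,5S,8aR)-5-(hydroxymethyl)-2,5,8a-trimethyl-7-(phenylsulfonyl)-4a,5,6,7,8,8a-hexahydronaphthalen-1(4H)-one (C7 epimers)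
Conditions: Cp2TiCl2 (10 mol%), 4CzIPN (2 mol%), Hantzsch ester (1.5 equiv), THF, blue LEDs (450 nm), rt
Reagents that add atoms: none
Why: Proposed new method: visible-light titanocene catalysis (reduced 4CzIPN turns Cp2TiCl2 into the trivalent titanium species Cp2TiCl, Hantzsch ester supplying electrons and protons) is known for epoxide opening followed by intermolecular Giese addition or 5-exo closure, whereas here both epoxide epimers must open to one planar tertiary β-titanoxy radical at C4 that closes 6-endo on the CH2 terminus of the 2-sulfonylallyl acceptor (5-exo would hit the sulfonyl-bearing carbon) through a chair in which the bulky CH2OTi group sits equatorial, away from the axial C10 methyl, so that the C3–C4 bond, ring A and the quaternary C4 (CH2OH β, CH3 α) arise diastereoconvergently before the α-sulfonyl radical is reduced and protonated; the closest known reaction is the Nugent–RajanBabu titanocene-mediated epoxide radical cyclisation.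

Step 5
Reactants: 8 bicyclic enone
Product: 9 tosylhydrazone of 8
Conditions: TsNHNH2, AcOH (cat.), MeOH, 50 °C
Reagents that add atoms: 4-methylbenzenesulfonohydrazide, Cc1ccc(cc1)S(=O)(=O)NN
Why: Acid-catalysed condensation of the enone carbonyl with the sulfonyl hydrazide (hydrazone formation); no stereocentre is touched.

Step 6
Reactants: 9 tosylhydrazone
Product: 12 [(1S,4aS,8aS)-1,4a,6-trimethyl-3-(phenylsulfonyl)-1,2,3,4,4a,7,8,8a-octahydronaphthalen-1-yl]methanol, via allylic tosylhydrazine 10 (not isolated), via allylic diazene 11 (not isolated)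
Conditions: catecholborane, CHCl3, 0 °C → rt; then NaOAc·3H2O, reflux
Reagents that add atoms: none
Why: Kabalka-type reductive 1,3-transposition: hydride adds to C=N, sulfinate is eliminated and the allylic diazene loses N2 by a retro-ene shift that delivers H to C7 and leaves the C8=C9 alkene; no new stereocentre.

Step 7
Reactants: 12 alkene sulfone
Product: 13 [(1S,4aS,8aS)-1,4a,6-trimethyl-1,2,3,4,4a,7,8,8a-octahydronaphthalen-1-yl]methanol
Conditions: Na(Hg) (6%), Na2HPO4, MeOH/THF, −20 °C → rt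
Reagents that add atoms: none
Why: Single-electron reductive desulfonylation of the secondary alkyl phenyl sulfone; the isolated trisubstituted alkene and the alcohol are inert.

Step 8
Reactants: 13 alkene alcohol
Product: 14 (1R,2R,4aR,5S,8aR)-1-bromo-5-(hydroxymethyl)-2,5,8a-trimethyldecahydronaphthalen-2-ol (9β-Br, 8α-OH)
Conditions: NBS, acetone/H2O (4:1), 0 °C
Reagents that add atoms: N-bromosuccinimide, O=C1CCC(=O)N1Br; water, O
Why: Bromohydrin formation: the bromonium ion forms on the β face, away from the axial C10 methyl, and water opens it at the tertiary C8 from the α face (Markovnikov and trans-diaxial, Fürst–Plattner), which sets 8α-OH/8β-CH3 next to 9β-Br.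

Step 9
Reactants: 14 bromohydrin; 15 4,4,5,5-tetramethyl-2-vinyl-1,3,2-dioxaborolane
Product: 16 (1R,2R,4aS,5S,8aR)-5-(hydroxymethyl)-2,5,8a-trimethyl-1-[2-(4,4,5,5-tetramethyl-1,3,2-dioxaborolan-2-yl)ethyl]decahydronaphthalen-2-ol
Conditions: Ir[dF(CF3)ppy]2(dtbbpy)PF6 (1 mol%), (TMS)3SiH (1.5 equiv), 15 (5 equiv), 2,6-lutidine, MeCN/MeOH (4:1), blue LEDs (450 nm), rt
Reagents that add atoms: vinylboronic acid pinacol ester (15), C=CB1OC(C)(C)C(C)(C)O1
Why: Photochemical silyl-radical halogen-atom abstraction gives the C9 radical, which adds to the vinyl boronate (Giese reaction) from the β face, the only one not blocked by the two axial α groups (10-CH3 and 8-OH), so the new C9–C11 bond is β (anti to the C10 methyl, trans-diaxial to 8-OH) before the α-boryl radical takes H from the silane.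

Step 10
Reactants: 16 alkyl boronate; 17 2-chlorobuta-1,3-diene (chloroprene, stabilised solution)
Product: 18 (1R,2R,4aS,5S,8aR)-5-(hydroxymethyl)-2,5,8a-trimethyl-1-(3-methylidenepent-4-en-1-yl)decahydronaphthalen-2-ol
Conditions: Pd(OAc)2 (5 mol%), RuPhos (10 mol%), K3PO4, toluene/H2O (10:1), BHT, 80 °C, sealed tube
Reagents that add atoms: chloroprene (17), C=CC(Cl)=C
Why: B-alkyl Suzuki–Miyaura coupling (zerovalent palladium inserts into the alkenyl C–Cl bond, the primary alkyl boronate transmetalates) builds the 2-substituted buta-1,3-diene; no stereocentre is involved.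

Step 11
Reactants: 18 diene diol; 19 2-[bis(2,2,2-trifluoroethoxy)phosphoryl]acetic acid
Product: 20 C18 phosphonoacetate of 18
Conditions: EDC·HCl, DMAP (cat.), CH2Cl2, 0 °C → rt
Reagents that add atoms: bis(2,2,2-trifluoroethyl)phosphonoacetic acid (19), OC(=O)CP(=O)(OCC(F)(F)F)OCC(F)(F)F
Why: Carbodiimide (Steglich) esterification acylates only the primary C18 hydroxyl; the axial tertiary 8-OH does not react.

Step 12
Reactants: 20 phosphonoacetate; 21 4-[(tert-butyldimethylsilyl)oxy]benzaldehyde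
Product: 24 target (Z)-p-coumarate, via potassium phosphonate 22 (not isolated), via silyl ether 23 (not isolated)
Conditions: potassium hexamethyldisilazide (KHMDS, 1.05 equiv), 18-crown-6, THF, −78 °C; 21; then AcOH, TBAF, 0 °C; amber glassware
Reagents that add atoms: 4-[(tert-butyldimethylsilyl)oxy]benzaldehyde (21), O=Cc1ccc(O[Si](C)(C)C(C)(C)C)cc1
Why: Still–Gennari olefination (trifluoroethyl phosphonate, dissociated potassium counter-ion) gives the Z-enoate under kinetic control, and buffered fluoride then removes the phenolic silyl group in the same flask without Z/E isomerisation.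

**Compound list**
1 | (S)-(+)-carvone, (5S)-2-methyl-5-(prop-1-en-2-yl)cyclohex-2-en-1-one | CC1=CC[C@@H](CC1=O)C(C)=C | starting material
2 | lithium 6-methyl-3-(prop-1-en-2-yl)cyclohexa-1,5-dien-1-olate (kinetic α′-enolate of 1, ring stereocentre as in 1) | [Li+].[O-]C1=C[C@@H](C(C)=C)CC=C1C | intermediate (not isolated)
3 | 6-methylcarvone, (5S)-2,6-dimethyl-5-(prop-1-en-2-yl)cyclohex-2-en-1-one, C6 epimers | O=C1C(C)=CC[C@H](C(C)=C)C1C | intermediate
4 | 2,3-bis(phenylsulfonyl)prop-1-ene | C=C(CS(=O)(=O)c1ccccc1)S(=O)(=O)c1ccccc1 | starting material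
5 | lithium 2,6-dimethyl-3-(prop-1-en-2-yl)cyclohexa-1,5-dien-1-olate (enolate of 3) | [Li+].[O-]C1=C(C)[C@@H](C(C)=C)CC=C1C | intermediate (not isolated)
6 | (5R,6R)-2,6-dimethyl-6-[2-(phenylsulfonyl)prop-2-en-1-yl]-5-(prop-1-en-2-yl)cyclohex-2-en-1-one (6-CH3 cis, sulfonylallyl trans to isopropenyl) | O=C1C(C)=CC[C@H](C(C)=C)[C@@]1(C)CC(=C)S(=O)(=O)c1ccccc1 | intermediate
7 | (5S,6R)-2,6-dimethyl-5-(2-methyloxiran-2-yl)-6-[2-(phenylsulfonyl)prop-2-en-1-yl]cyclohex-2-en-1-one, about 1:1 at the oxirane carbon | O=C1C(C)=CC[C@H](C2(C)CO2)[C@@]1(C)CC(=C)S(=O)(=O)c1ccccc1 | intermediate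
8 | (4aR,5S,8aR)-5-(hydroxymethyl)-2,5,8a-trimethyl-7-(phenylsulfonyl)-4a,5,6,7,8,8a-hexahydronaphthalen-1(4H)-one, C7 epimers (trans-fused; 4a-H and CH2OH β, 5-CH3 and 8a-CH3 α) | O=C1C(C)=CC[C@@H]2[C@@](C)(CO)CC(S(=O)(=O)c3ccccc3)C[C@@]12C | intermediate
9 | tosylhydrazone (4-methylbenzenesulfonohydrazone) of 8 at C1 | Cc1ccc(cc1)S(=O)(=O)NN=C1C(C)=CC[C@@H]2[C@@](C)(CO)CC(S(=O)(=O)c3ccccc3)C[C@@]12C | intermediate
10 | allylic N′-tosylhydrazine (C=N of 9 reduced, drawn boron-free) | Cc1ccc(cc1)S(=O)(=O)NNC1C(C)=CC[C@@H]2[C@@](C)(CO)CC(S(=O)(=O)c3ccccc3)C[C@@]12C | intermediate (not isolated)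
11 | allylic diazene (10 after loss of toluenesulfinate) | N=NC1C(C)=CC[C@@H]2[C@@](C)(CO)CC(S(=O)(=O)c3ccccc3)C[C@@]12C | intermediate (not isolated)
12 | [(1S,4aS,8aS)-1,4a,6-trimethyl-3-(phenylsulfonyl)-1,2,3,4,4a,7,8,8a-octahydronaphthalen-1-yl]methanol, C3 epimers | C1=C(C)CC[C@@H]2[C@@](C)(CO)CC(S(=O)(=O)c3ccccc3)C[C@@]12C | intermediate
13 | [(1S,4aS,8aS)-1,4a,6-trimethyl-1,2,3,4,4a,7,8,8a-octahydronaphthalen-1-yl]methanol (Δ8 alkene, 18-OH) | C1=C(C)CC[C@@H]2[C@@](C)(CO)CCC[C@@]12C | intermediate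
14 | (1R,2R,4aR,5S,8aR)-1-bromo-5-(hydroxymethyl)-2,5,8a-trimethyldecahydronaphthalen-2-ol (9β-Br, 8α-OH, trans-diaxial) | Br[C@@H]1[C@]2(C)CCC[C@](C)(CO)[C@H]2CC[C@@]1(C)O | intermediate
15 | 4,4,5,5-tetramethyl-2-vinyl-1,3,2-dioxaborolane | C=CB1OC(C)(C)C(C)(C)O1 | starting material
16 | (1R,2R,4aS,5S,8aR)-5-(hydroxymethyl)-2,5,8a-trimethyl-1-[2-(4,4,5,5-tetramethyl-1,3,2-dioxaborolan-2-yl)ethyl]decahydronaphthalen-2-ol | CC1(C)OB(CC[C@@H]2[C@]3(C)CCC[C@](C)(CO)[C@H]3CC[C@@]2(C)O)OC1(C)C | intermediate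
17 | 2-chlorobuta-1,3-diene (chloroprene) | C=CC(Cl)=C | starting material
18 | (1R,2R,4aS,5S,8aR)-5-(hydroxymethyl)-2,5,8a-trimethyl-1-(3-methylidenepent-4-en-1-yl)decahydronaphthalen-2-ol | C=CC(=C)CC[C@@H]1[C@]2(C)CCC[C@](C)(CO)[C@H]2CC[C@@]1(C)O | intermediate
19 | 2-[bis(2,2,2-trifluoroethoxy)phosphoryl]acetic acid | OC(=O)CP(=O)(OCC(F)(F)F)OCC(F)(F)F | starting material
20 | [(1S,4aR,5R,6R,8aS)-6-hydroxy-1,4a,6-trimethyl-5-(3-methylidenepent-4-en-1-yl)decahydronaphthalen-1-yl]methyl 2-[bis(2,2,2-trifluoroethoxy)phosphoryl]acetate | C=CC(=C)CC[C@@H]1[C@]2(C)CCC[C@](C)(COC(=O)CP(=O)(OCC(F)(F)F)OCC(F)(F)F)[C@H]2CC[C@@]1(C)O | intermediate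
21 | 4-[(tert-butyldimethylsilyl)oxy]benzaldehyde | O=Cc1ccc(O[Si](C)(C)C(C)(C)C)cc1 | starting material
22 | potassium salt of the phosphonate carbanion of 20 | [K+].C=CC(=C)CC[C@@H]1[C@]2(C)CCC[C@](C)(COC(=O)[CH-]P(=O)(OCC(F)(F)F)OCC(F)(F)F)[C@H]2CC[C@@]1(C)O | intermediate (not isolated)
23 | O-tert-butyldimethylsilyl ether of the target (Z) | C=CC(=C)CC[C@@H]1[C@]2(C)CCC[C@](C)(COC(=O)/C=C\c3ccc(O[Si](C)(C)C(C)(C)C)cc3)[C@H]2CC[C@@]1(C)O | intermediate (not isolated)
24 | [(1S,4aR,5R,6R,8aS)-6-hydroxy-1,4a,6-trimethyl-5-(3-methylidenepent-4-en-1-yl)decahydronaphthalen-1-yl]methyl (2Z)-3-(4-hydroxyphenyl)prop-2-enoate | C=CC(=C)CC[C@@H]1[C@]2(C)CCC[C@](C)(COC(=O)/C=C\c3ccc(O)cc3)[C@H]2CC[C@@]1(C)O | target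

**Totals**
Total step count: 12. Longest linear sequence: 12 steps from (S)-carvone; all other building blocks are bought.

**Steps most likely to fail, with fallbacks**

Step 4 (the proposed new step). The risks are premature reduction of the C4 radical and weak control at C4. The fallback sets out from 6 and uses known iron-hydride chemistry in place of the epoxide route. Ene-type allylic chlorination of the isopropenyl group (Ca(OCl)2, CO2, CH2Cl2/H2O) gives the allylic chloride F1. CsOAc in DMF gives the allylic acetate F2. The MHAT cyclisation (Fe(acac)3, PhSiH3, EtOH/ethylene glycol, 60 °C) puts H on the CH2 terminus and closes the same C3–C4 bond 6-endo onto the vinyl sulfone, giving the bicyclic acetate F3 (C4 epimers separated). K2CO3/MeOH then returns to 8.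

Step 9. The risks are reduction of the hindered C9 radical before it adds, and epoxide closure of the bromohydrin. The fallback sets out from 14 with a thermal tin-hydride chain and a faster acceptor. Bu3SnH/AIBN (slow addition, benzene, 80 °C) with N-methoxy-N-methylacrylamide gives the Weinreb amide F4. Vinylmagnesium bromide gives the vinyl ketone F5. Wittig methylenation (Ph3P=CH2) builds the diene by carbonyl olefination and rejoins the route at 18, so step 10 is bypassed.

Step 10. The risks are slow transmetalation of the alkyl pinacol boronate and chloroprene polymerisation. The fallback sets out from 16 and is a transition-metal-free Zweifel olefination. Buta-1,3-dien-2-ylmagnesium chloride (from 17 and Mg) in THF/DMSO forms the dienyl boronate complex F6 (not isolated). I2 followed by NaOMe triggers the 1,2-shift and elimination to give 18.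

Further compounds
F1 | step 4 | 6 with the isopropenyl group replaced by 3-chloroprop-1-en-2-yl | O=C1C(C)=CC[C@H](C(=C)CCl)[C@@]1(C)CC(=C)S(=O)(=O)c1ccccc1
F2 | step 4 | 6 with the isopropenyl group replaced by 3-acetoxyprop-1-en-2-yl | O=C1C(C)=CC[C@H](C(=C)COC(C)=O)[C@@]1(C)CC(=C)S(=O)(=O)c1ccccc1
F3 | step 4 | O-acetate of 8 | O=C1C(C)=CC[C@@H]2[C@@](C)(COC(C)=O)CC(S(=O)(=O)c3ccccc3)C[C@@]12C
F4 | step 9 | N-methoxy-N-methyl-3-[(1R,2R,4aS,5S,8aR)-2-hydroxy-5-(hydroxymethyl)-2,5,8a-trimethyldecahydronaphthalen-1-yl]propanamide | CON(C)C(=O)CC[C@@H]1[C@]2(C)CCC[C@](C)(CO)[C@H]2CC[C@@]1(C)O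
F5 | step 9 | 5-[(1R,2R,4aS,5S,8aR)-2-hydroxy-5-(hydroxymethyl)-2,5,8a-trimethyldecahydronaphthalen-1-yl]pent-1-en-3-one | C=CC(=O)CC[C@@H]1[C@]2(C)CCC[C@](C)(CO)[C@H]2CC[C@@]1(C)O
F6 | step 10 | chloromagnesium (buta-1,3-dien-2-yl)boronate complex of 16 (drawn with the hydroxyls protonated) | C=CC(=C)[B-]1(CC[C@@H]2[C@]3(C)CCC[C@](C)(CO)[C@H]3CC[C@@]2(C)O)OC(C)(C)C(C)(C)O1.[Mg+]Cl
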